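**Retrosynthetic overview**
1. Feature: in the only ring, carbocycle C1–C6 (C1 tertiary carbinol, C4 with Cl and CH3, C5 with Br; C7 is the exocyclic carbon on C1), the oxygenated quaternary C1 lies para to the methyl-bearing C4. With C4=C5 restored, the ring is a cyclohexene made of isoprene (C3–C6) and a C1=C2 acrolein carrying a heteroatom on C1.
2. Endgame: C7=CH2 comes from a C7 ketone. The trans C4–Cl/C5–Br pair comes from a C1–O–C4 bridged bromo ether opened by chloride with retention. That ether arises by bromoetherification of the cyclohexenol, so C1 relays C4 and C5.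
3. C7–C8: an enantiopure six-carbon Grignard side chain (propane-1,3-diol, 2-bromopropene, kinetic resolution) adds to the bridgehead aldehyde.
4. C1–O comes from C1–Br with inversion through an epoxy ether. The bromo aldehyde comes from the catalytic enantioselective Diels–Alder reaction of isoprene with 2-bromoacrolein.
5. Ring order: the carbocycle is closed first (step 2); a temporary oxa-bridge is closed in step 4 and reopened in step 15.

Key step: step 2

Assumption: the sense of induction in the cycloaddition is taken from the formyl C–H···O binding model for 2-substituted acroleins on this catalyst class, which points to the (S)-diphenylprolinol series for the (R)-bromo aldehyde; should the sense prove opposite, the mirror-image catalyst is used and nothing else changes.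

**Step 1**
Reactants: 1 acrolein
Product: 3 2-bromoacrolein, via 2,3-dibromopropanal 2 (not isolated)
Conditions: Br2 (1.0 equiv), CH2Cl2, −78 °C; then Et3N (1.05 equiv), −78 to 0 °C
Reagents that add atoms: bromine, BrBr
Why: Electrophilic bromination of the alkene followed by base-induced dehydrobromination at the acidic α-hydrogen of 2 is the standard bromination–elimination route to 2-haloenals, and no stereocenter survives.

**Step 2**
Reactants: 3 2-bromoacrolein; 4 isoprene
Product: 5 (R)-1-bromo-4-methylcyclohex-3-ene-1-carbaldehyde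
Conditions: (S)-3,3-diphenyl-1-(2-methylphenyl)tetrahydro-1H,3H-pyrrolo[1,2-c][1,3,2]oxazaborole (10 mol %; from (S)-α,α-diphenyl-2-pyrrolidinemethanol and 2-methylphenylboronic acid, toluene, reflux, −H2O) protonated with HN(SO2CF3)2 (9 mol %), 4 (5 equiv), CH2Cl2, −78 °C
Reagents that add atoms: none
Why: Protonation of the oxazaborolidine nitrogen by HN(SO2CF3)2 makes boron strongly Lewis acidic; it binds the formyl oxygen of 3 on the convex face of the bicycle, and a formyl C–H···O contact to the ring oxygen holds the s-trans enal over the neighbouring phenyl group, which lowers the LUMO and screens one π-face. Isoprene adds to the open face in a concerted, asynchronous and suprafacial [4+2] cycloaddition in which C2–C3 forms ahead of C1–C6; the closest known reaction type is this very one, the boron-Lewis-acid-catalysed enantioselective Diels–Alder reaction of 2-haloacroleins with simple dienes. The carbocycle C1–C6, the only ring of the target, is closed intermolecularly by these two σ-bonds as a cyclohexene with its alkene at C4=C5. The one new stereocenter, quaternary C1, is controlled by the catalyst alone: bonding of C6 to the Re face of the bromine-bearing carbon should give the R configuration. The step needs para regioselectivity, secured by the methyl group of 4, which enlarges the HOMO coefficient at the adjoining terminal CH2 (future C3) so that it pairs with the β-carbon C2 of the activated enal; endo/exo selectivity is irrelevant because 4 creates no further stereocenter. The α-bromine raises the reactivity of the dienophile and later serves as the leaving group for the C1 oxygen.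

**Step 3**
Reactants: 5 (R)-1-bromo-4-methylcyclohex-3-ene-1-carbaldehyde
Product: 7 (S)-1-(dimethoxymethyl)-4-methylcyclohex-3-en-1-ol, via spiro epoxy ether 6 (not isolated)
Conditions: NaOMe (1.2 equiv), MeOH, 0 °C to rt
Reagents that add atoms: sodium methoxide, C[O-].[Na+]; methanol, CO
Why: In the epoxy-ether reaction of α-halo carbonyl compounds, methoxide adds to the aldehyde, the hemiacetal alkoxide displaces the tertiary bromide from the rear, and methanolysis of 6 at its acetal carbon leaves the new C1–O bond untouched, so C1 is inverted to the configuration of the target.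

**Step 4**
Reactants: 7 (S)-1-(dimethoxymethyl)-4-methylcyclohex-3-en-1-ol
Product: 8 (1R,2R,4S)-2-bromo-4-(dimethoxymethyl)-1-methyl-7-oxabicyclo[2.2.1]heptane (bromine endo)
Conditions: NBS (1.1 equiv), CH2Cl2, 0 °C, dark
Reagents that add atoms: N-bromosuccinimide, O=C1CCC(=O)N1Br
Why: In this bromoetherification, bromonium formation at C4=C5 is reversible and only the ion on the face opposite the C1 hydroxyl can be trapped irreversibly, by Markovnikov attack of that oxygen on tertiary C4 through a boat, so anti addition sets C4 (O) and C5 (Br) from C1.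

**Step 5**
Reactants: 8 bridged bromo ether acetal
Product: 9 (1S,3R,4R)-3-bromo-4-methyl-7-oxabicyclo[2.2.1]heptane-1-carbaldehyde
Conditions: CF3CO2H/H2O (1:1), CHCl3, 0 °C to rt
Reagents that add atoms: water, O
Why: Acid-catalysed acetal hydrolysis should release the aldehyde, since the bridged ether and the secondary bromide tolerate aqueous acid and the bridgehead aldehyde has no α-hydrogen to epimerise.

**Step 6**
Reactants: 10 propane-1,3-diol
Product: 11 3-((tert-butyldimethylsilyl)oxy)propan-1-ol
Conditions: NaH (1.0 equiv), THF, rt; then TBSCl (1.0 equiv)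
Reagents that add atoms: tert-butyldimethylsilyl chloride, CC(C)(C)[Si](C)(C)Cl
Why: O-Silylation of the sparingly soluble monosodium alkoxide is the standard way to monoprotect a symmetrical diol.

**Step 7**
Reactants: 11 3-((tert-butyldimethylsilyl)oxy)propan-1-ol
Product: 12 3-((tert-butyldimethylsilyl)oxy)propanal
Conditions: 2,2,6,6-tetramethylpiperidine-1-oxyl (10 mol %), PhI(OAc)2 (1.1 equiv), CH2Cl2, rt
Reagents that add atoms: none
Why: The oxoammonium-mediated (nitroxyl/PhI(OAc)2) oxidation stops at the aldehyde and is free of base, so β-elimination of the silyloxy group is avoided.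

**Step 8**
Reactants: 13 2-bromopropene; 12 3-((tert-butyldimethylsilyl)oxy)propanal
Product: 15 rac-5-((tert-butyldimethylsilyl)oxy)-2-methylpent-1-en-3-ol, via isopropenylmagnesium bromide 14 (not isolated)
Conditions: 13, Mg, THF, rt to 40 °C; then 12, −78 to 0 °C; aq NH4Cl
Reagents that add atoms: none
Why: Grignard addition of an alkenylmagnesium halide to an unhindered aldehyde gives the allylic alcohol, here as the racemate that step 9 resolves.

**Step 9**
Reactants: 15 rac-5-((tert-butyldimethylsilyl)oxy)-2-methylpent-1-en-3-ol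
Product: 16 (R)-5-((tert-butyldimethylsilyl)oxy)-2-methylpent-1-en-3-ol
Conditions: Ti(OiPr)4 (0.2 equiv), diisopropyl L-(+)-tartrate (0.24 equiv), t-BuOOH (0.6 equiv), 4 Å MS, CH2Cl2, −20 °C
Reagents that add atoms: none
Why: In the Sharpless kinetic resolution with the L-(+)-tartrate catalyst the (S)-enantiomer of a 2-methyl-1-alken-3-ol is epoxidised much faster, so running past half conversion should leave the (R)-alcohol, which fixes the side-chain carbinol centre.

**Step 10**
Reactants: 16 (R)-allylic alcohol
Product: 17 (R)-5-((tert-butyldimethylsilyl)oxy)-3-((tert-butyldiphenylsilyl)oxy)-2-methylpent-1-ene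
Conditions: TBDPSCl, imidazole, DMF, rt
Reagents that add atoms: tert-butyldiphenylsilyl chloride, CC(C)(C)[Si](Cl)(c1ccccc1)c1ccccc1
Why: Imidazole-promoted O-silylation does not touch the stereocenter and installs a bulky, weakly Lewis-basic ether chosen to withstand BCl3 in step 15.

**Step 11**
Reactants: 17 bis-silyl ether
Product: 18 (R)-3-((tert-butyldiphenylsilyl)oxy)-4-methylpent-4-en-1-ol
Conditions: camphor-10-sulfonic acid (10 mol %), MeOH/CH2Cl2, 0 °C
Reagents that add atoms: none
Why: Acid-catalysed methanolysis removes the primary TBS ether far faster than the hindered secondary TBDPS ether, a standard selective desilylation.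

**Step 12**
Reactants: 18 primary alcohol
Product: 19 (R)-5-bromo-3-((tert-butyldiphenylsilyl)oxy)-2-methylpent-1-ene
Conditions: CBr4, PPh3, CH2Cl2, 0 °C
Reagents that add atoms: carbon tetrabromide, BrC(Br)(Br)Br
Why: The Appel reaction converts the primary alcohol into the bromide by SN2 displacement of the oxyphosphonium group under neutral conditions that spare the allylic silyl ether.

**Step 13**
Reactants: 19 (R)-bromide; 9 bridgehead aldehyde
Product: 21 (4R)-1-[(1S,3R,4R)-3-bromo-4-methyl-7-oxabicyclo[2.2.1]heptan-1-yl]-4-((tert-butyldiphenylsilyl)oxy)-5-methylhex-5-en-1-ol (both C7 epimers), via side-chain Grignard reagent 20 (not isolated)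
Conditions: 19, Mg turnings, THF, rt; then 9, THF, −78 to −20 °C; aq NH4Cl
Reagents that add atoms: none
Why: Grignard addition to a non-enolisable aldehyde at low temperature outruns any attack on the secondary bromide, and the new C7 carbinol centre forms as a mixture that step 14 erases.

**Step 14**
Reactants: 21 carbinol mixture
Product: 22 (R)-1-[(1S,3R,4R)-3-bromo-4-methyl-7-oxabicyclo[2.2.1]heptan-1-yl]-4-((tert-butyldiphenylsilyl)oxy)-5-methylhex-5-en-1-one
Conditions: Dess–Martin periodinane, CH2Cl2, 0 °C to rt
Reagents that add atoms: none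
Why: The Dess–Martin oxidation converts both epimers into one ketone under mild conditions that leave alkene, bromide and silyl ether alone.

**Step 15**
Reactants: 22 bridged bromo ether ketone
Product: 23 (R)-1-[(1S,3R,4R)-3-bromo-4-chloro-1-hydroxy-4-methylcyclohexyl]-4-((tert-butyldiphenylsilyl)oxy)-5-methylhex-5-en-1-one
Conditions: BCl3 (1.2 equiv), CH2Cl2, −78 °C; then H2O (pH 7 buffer)
Reagents that add atoms: boron trichloride, ClB(Cl)Cl
Why: Proposed new method: BCl3 should bind the C7 ketone and the bridging oxygen as a five-membered chelate (closest known reaction types: carbonyl-directed boron trihalide cleavage of ethers and boron trihalide opening of 7-oxanorbornanes and cineoles); C1–O cannot ionise next to the carbonyl, so the tertiary C4–O bond breaks with help from the endo C5 bromine lying nearly antiperiplanar to it, and the bromonium ion so formed on the lower face (the reverse of step 4) is opened by chloride at the more substituted C4 from the upper face where the chloroborate sits, a double inversion that puts Cl in the place of oxygen (retention at C4) and leaves C5 untouched.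

**Step 16**
Reactants: 23 α-hydroxy ketone
Product: 24 (1S,3R,4R)-3-bromo-1-[(R)-5-((tert-butyldiphenylsilyl)oxy)-6-methylhepta-1,6-dien-2-yl]-4-chloro-4-methylcyclohexan-1-ol
Conditions: Cp2TiMe2 (4 equiv), toluene, 70 °C, dark
Reagents that add atoms: dimethyltitanocene, C[Ti](C)(C1C=CC=C1)C1C=CC=C1
Why: In the Petasis methylenation the thermally generated Cp2Ti=CH2 is non-basic and reacts with the hindered ketone through an oxatitanacyclobutane, so the C–Cl and C–Br bonds are spared, and the excess reagent covers the equivalent taken up by the free C1 hydroxyl.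

**Step 17**
Reactants: 24 silyl ether
Product: 25 (1S,3R,4R)-3-bromo-4-chloro-1-[(R)-5-hydroxy-6-methylhepta-1,6-dien-2-yl]-4-methylcyclohexan-1-ol (target)
Conditions: Bu4NF/AcOH (1:1), THF, 0 °C to rt
Reagents that add atoms: none
Why: Fluoride-mediated desilylation is driven by the Si–F bond and is buffered with AcOH so that no basic fluoride or alkoxide can trigger loss of HCl or HBr, and no stereocenter is touched.

**Compound list**
1 | acrolein | C=CC=O | starting material
2 | 2,3-dibromopropanal (racemic) | O=CC(Br)CBr | intermediate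
3 | 2-bromoacrolein | C=C(Br)C=O | intermediate
4 | isoprene | C=CC(C)=C | starting material
5 | (R)-1-bromo-4-methylcyclohex-3-ene-1-carbaldehyde | O=C[C@@]1(Br)CCC(C)=CC1 | intermediate
6 | (3S)-2-methoxy-6-methyl-1-oxaspiro[2.5]oct-5-ene (epimers at C2) | COC1O[C@]12CCC(C)=CC2 | intermediate
7 | (S)-1-(dimethoxymethyl)-4-methylcyclohex-3-en-1-ol | COC(OC)[C@]1(O)CCC(C)=CC1 | intermediate
8 | (1R,2R,4S)-2-bromo-4-(dimethoxymethyl)-1-methyl-7-oxabicyclo[2.2.1]heptane | COC(OC)[C@@]12CC[C@@](C)(O1)[C@H](Br)C2 | intermediate
9 | (1S,3R,4R)-3-bromo-4-methyl-7-oxabicyclo[2.2.1]heptane-1-carbaldehyde | O=C[C@@]12CC[C@@](C)(O1)[C@H](Br)C2 | intermediate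
10 | propane-1,3-diol | OCCCO | starting material
11 | 3-((tert-butyldimethylsilyl)oxy)propan-1-ol | OCCCO[Si](C)(C)C(C)(C)C | intermediate
12 | 3-((tert-butyldimethylsilyl)oxy)propanal | O=CCCO[Si](C)(C)C(C)(C)C | intermediate
13 | 2-bromopropene | C=C(C)Br | starting material
14 | isopropenylmagnesium bromide | C=C(C)[Mg]Br | intermediate
15 | rac-5-((tert-butyldimethylsilyl)oxy)-2-methylpent-1-en-3-ol | C=C(C)C(O)CCO[Si](C)(C)C(C)(C)C | intermediate
16 | (R)-5-((tert-butyldimethylsilyl)oxy)-2-methylpent-1-en-3-ol | C=C(C)[C@H](O)CCO[Si](C)(C)C(C)(C)C | intermediate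
17 | (R)-5-((tert-butyldimethylsilyl)oxy)-3-((tert-butyldiphenylsilyl)oxy)-2-methylpent-1-ene | C=C(C)[C@H](O[Si](c1ccccc1)(c1ccccc1)C(C)(C)C)CCO[Si](C)(C)C(C)(C)C | intermediate
18 | (R)-3-((tert-butyldiphenylsilyl)oxy)-4-methylpent-4-en-1-ol | C=C(C)[C@H](O[Si](c1ccccc1)(c1ccccc1)C(C)(C)C)CCO | intermediate
19 | (R)-5-bromo-3-((tert-butyldiphenylsilyl)oxy)-2-methylpent-1-ene | C=C(C)[C@H](O[Si](c1ccccc1)(c1ccccc1)C(C)(C)C)CCBr | intermediate
20 | (R)-(3-((tert-butyldiphenylsilyl)oxy)-4-methylpent-4-en-1-yl)magnesium bromide | C=C(C)[C@H](O[Si](c1ccccc1)(c1ccccc1)C(C)(C)C)CC[Mg]Br | intermediate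
21 | (4R)-1-[(1S,3R,4R)-3-bromo-4-methyl-7-oxabicyclo[2.2.1]heptan-1-yl]-4-((tert-butyldiphenylsilyl)oxy)-5-methylhex-5-en-1-ol (C7 epimers) | C=C(C)[C@H](O[Si](c1ccccc1)(c1ccccc1)C(C)(C)C)CCC(O)[C@@]12CC[C@@](C)(O1)[C@H](Br)C2 | intermediate
22 | (R)-1-[(1S,3R,4R)-3-bromo-4-methyl-7-oxabicyclo[2.2.1]heptan-1-yl]-4-((tert-butyldiphenylsilyl)oxy)-5-methylhex-5-en-1-one | C=C(C)[C@H](O[Si](c1ccccc1)(c1ccccc1)C(C)(C)C)CCC(=O)[C@@]12CC[C@@](C)(O1)[C@H](Br)C2 | intermediate
23 | (R)-1-[(1S,3R,4R)-3-bromo-4-chloro-1-hydroxy-4-methylcyclohexyl]-4-((tert-butyldiphenylsilyl)oxy)-5-methylhex-5-en-1-one | C=C(C)[C@H](O[Si](c1ccccc1)(c1ccccc1)C(C)(C)C)CCC(=O)[C@]1(O)CC[C@@](C)(Cl)[C@H](Br)C1 | intermediate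
24 | (1S,3R,4R)-3-bromo-1-[(R)-5-((tert-butyldiphenylsilyl)oxy)-6-methylhepta-1,6-dien-2-yl]-4-chloro-4-methylcyclohexan-1-ol | C=C(C)[C@H](O[Si](c1ccccc1)(c1ccccc1)C(C)(C)C)CCC(=C)[C@]1(O)CC[C@@](C)(Cl)[C@H](Br)C1 | intermediate
25 | (1S,3R,4R)-3-bromo-4-chloro-1-[(R)-5-hydroxy-6-methylhepta-1,6-dien-2-yl]-4-methylcyclohexan-1-ol | C=C(C)[C@H](O)CCC(=C)[C@]1(O)CC[C@@](C)(Cl)[C@H](Br)C1 | target

**Totals**
- Total step count: 17.
- Longest linear sequence: 12 steps (steps 6–17, from propane-1,3-diol).
- The ring branch runs over 10 steps (steps 1–5 and 13–17).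

**Steps most likely to fail**

1. **Step 15.**
   - What may go wrong: C4 may ionise without bromine participation, so that chloride enters from the lower face or a proton is lost to give an alkene. Electrophilic bromine may be expelled back to the cyclohexene. BCl3 may attack the allylic silyl ether.
   - Fallback (known chemistry only), from 22 back to 23: zinc dust in AcOH/EtOH effects a Boord-type reductive elimination of the β-bromo ether. This gives (R)-4-((tert-butyldiphenylsilyl)oxy)-1-((S)-1-hydroxy-4-methylcyclohex-3-en-1-yl)-5-methylhex-5-en-1-one F1.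
   - TESOTf/2,6-lutidine then masks the C1 hydroxyl as the triethylsilyl ether of that hydroxy ketone F2, so that it cannot recapture a bromonium ion.
   - Bu4NBrCl2 in CH2Cl2 at −78 °C adds Br and Cl anti and in the Markovnikov sense (Cl on C4). It should react at the more electron-rich ring alkene, because the side-chain alkene is deactivated and shielded by its allylic silyloxy group. This gives the C1-O-triethylsilyl bromochloride F3, which is separated from its facial isomer by chromatography.
   - Pyridinium p-toluenesulfonate in MeOH removes the triethylsilyl group and the route is rejoined at 23.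

2. **Step 16.**
   - What may go wrong: methylenation of the hindered ketone flanked by a quaternary carbon may be slow. The free hydroxyl consumes reagent. α-Ketol rearrangement or thermal loss of HCl may occur at 70 °C.
   - Fallback, from 23 back to 24 (Peterson olefination): Me3SiCH2MgCl with CeCl3 (3 equiv) in THF at −78 °C adds to C7 to give the β-hydroxysilane diol F4. Brief treatment with HF·pyridine in THF at 0 °C triggers elimination of the silyl and C7 hydroxyl groups, and the route is rejoined at 24.

3. **Step 3.**
   - What may go wrong: E2 loss of HBr may compete and give a conjugated dienal. A hydride shift in the hemiacetal anion may give the methyl ester. Partial ionisation of the tertiary bromide would erode the enantiomeric purity at C1.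
   - Fallback, from 5 back to 7: NaBH4 in MeOH at 0 °C gives (R)-(1-bromo-4-methylcyclohex-3-en-1-yl)methanol F5.
   - K2CO3 in MeOH closes (S)-6-methyl-1-oxaspiro[2.5]oct-5-ene F6 by the same rear-side displacement at C1.
   - KOH in DMSO/H2O opens the epoxide at its CH2 carbon to give (S)-1-(hydroxymethyl)-4-methylcyclohex-3-en-1-ol F7.
   - Parikh–Doering oxidation of the primary alcohol gives (S)-1-hydroxy-4-methylcyclohex-3-ene-1-carbaldehyde F8.
   - HC(OMe)3 in MeOH with pyridinium p-toluenesulfonate forms the dimethyl acetal and the route is rejoined at 7.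

**Further compounds**
F1 | step 15 | (R)-4-((tert-butyldiphenylsilyl)oxy)-1-((S)-1-hydroxy-4-methylcyclohex-3-en-1-yl)-5-methylhex-5-en-1-one | C=C(C)[C@H](O[Si](c1ccccc1)(c1ccccc1)C(C)(C)C)CCC(=O)[C@]1(O)CCC(C)=CC1
F2 | step 15 | (R)-4-((tert-butyldiphenylsilyl)oxy)-5-methyl-1-((S)-4-methyl-1-((triethylsilyl)oxy)cyclohex-3-en-1-yl)hex-5-en-1-one | C=C(C)[C@H](O[Si](c1ccccc1)(c1ccccc1)C(C)(C)C)CCC(=O)[C@]1(O[Si](CC)(CC)CC)CCC(C)=CC1
F3 | step 15 | (R)-1-[(1S,3R,4R)-3-bromo-4-chloro-4-methyl-1-((triethylsilyl)oxy)cyclohexyl]-4-((tert-butyldiphenylsilyl)oxy)-5-methylhex-5-en-1-one | C=C(C)[C@H](O[Si](c1ccccc1)(c1ccccc1)C(C)(C)C)CCC(=O)[C@]1(O[Si](CC)(CC)CC)CC[C@@](C)(Cl)[C@H](Br)C1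
F4 | step 16 | (1S,3R,4R)-3-bromo-1-[(5R)-5-((tert-butyldiphenylsilyl)oxy)-2-hydroxy-6-methyl-1-(trimethylsilyl)hept-6-en-2-yl]-4-chloro-4-methylcyclohexan-1-ol (epimers at the new carbinol) | C=C(C)[C@H](O[Si](c1ccccc1)(c1ccccc1)C(C)(C)C)CCC(O)(C[Si](C)(C)C)[C@]1(O)CC[C@@](C)(Cl)[C@H](Br)C1
F5 | step 3 | (R)-(1-bromo-4-methylcyclohex-3-en-1-yl)methanol | OC[C@@]1(Br)CCC(C)=CC1
F6 | step 3 | (S)-6-methyl-1-oxaspiro[2.5]oct-5-ene | C1O[C@]12CCC(C)=CC2
F7 | step 3 | (S)-1-(hydroxymethyl)-4-methylcyclohex-3-en-1-ol | OC[C@]1(O)CCC(C)=CC1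
F8 | step 3 | (S)-1-hydroxy-4-methylcyclohex-3-ene-1-carbaldehyde | O=C[C@]1(O)CCC(C)=CC1
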